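**Retrosynthetic overview**
1. Glaucolide K ⇐ peracid epoxidation of the E-4,5-alkene (last event) and C8 methacrylation of a germacra-4,7(11)-dien-12,6-olide alcohol.
2. Ten-membered carbocycle (second ring) ⇐ C7–C8 bond by a ligand-controlled Ni/Cr (Nozaki–Hiyama–Kishi) macrocyclization of a β-iodobutenolide aldehyde (new step, sets C8).
3. Butenolide (first ring) ⇐ iodolactonization of an axially chiral allenoate ⇐ palladium-catalysed carbonylation of a propargylic carbonate ⇐ asymmetric alkynylation of an enal with propargyl acetate (sets C6, brings C13–OAc).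
4. C1/C10 (first stereocentres) ⇐ chiral phosphoric acid-catalysed (Z)-crotylboration of the C1 aldehyde cut from geranyl acetate.

Assumption: atoms carry germacrane numbers (ring C1–C10, lactone C11–C13, methyls C14 on C10 and C15 on C4); the given SMILES is read as 1S,4R,5R,6S,8S,10S.

**Route**

Step 1
Reactants: 1 geranyl acetate
Product: 4 (2E)-3-methyl-6-oxohex-2-en-1-yl acetate, via 6,7-epoxygeranyl acetate 2 (not isolated), via 6,7-dihydroxy-6,7-dihydrogeranyl acetate 3 (not isolated)
Conditions: mCPBA (1.05 equiv), CH2Cl2, −20 to 0 °C; then H5IO6 (1.2 equiv), THF/H2O, 0 °C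
Reagents that add atoms: mCPBA (3-chloroperoxybenzoic acid), O=C(OO)c1cccc(Cl)c1; water, O (its oxygen sits only in diol 3)
Why: Prilezhaev epoxidation picks the electron-rich 6,7-alkene (the 2,3-alkene is deactivated by the allylic acetate) and periodic acid hydrolyses the epoxide and cleaves the glycol to the aldehyde; no stereocentre is carried on.

Step 2
Reactants: 4 (2E)-3-methyl-6-oxohex-2-en-1-yl acetate, 5 (Z)-crotylboronic acid pinacol ester
Product: 7 (2E,6S,7S)-6-hydroxy-3,7-dimethylnona-2,8-dien-1-yl acetate, via pinacol borate ester 6 (not isolated)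
Conditions: (R)-3,3′-bis(2,4,6-triisopropylphenyl)-1,1′-binaphthyl-2,2′-diyl hydrogen phosphate (5 mol%), 5 (1.2 equiv), 4 Å MS, toluene, −30 °C; aq. NaHCO3 work-up
Reagents that add atoms: none
Why: Chiral phosphoric acid-catalysed crotylboration through a chair six-membered transition state in which the acid hydrogen-bonds the boronate oxygen and the formyl hydrogen, so the Z-crotyl geometry gives the syn C1-OH/C10-Me pair and Re-face attack fixes 1S,10S (first stereocentres; expected ≥95% ee, dr ≥20:1).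

Step 3
Reactants: 7 (2E,6S,7S)-6-hydroxy-3,7-dimethylnona-2,8-dien-1-yl acetate
Product: 9 (2E,6S,7S)-6-hydroxy-3,7-dimethylnona-2,8-dienal, via (2E,6S,7S)-3,7-dimethylnona-2,8-diene-1,6-diol 8 (not isolated)
Conditions: K2CO3 (0.3 equiv), MeOH, 0 °C to rt; concentrate, filter; then MnO2 (15 equiv), CH2Cl2, rt
Reagents that add atoms: none
Why: Zemplén-type methanolysis frees the primary allylic alcohol and MnO2 oxidises only allylic alcohols, so the E-enal forms while the secondary C1 carbinol and C1/C10 stay untouched.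

Step 4
Reactants: 9 (2E,6S,7S)-6-hydroxy-3,7-dimethylnona-2,8-dienal
Product: 10 (3S,4S,7E)-3,7-dimethyl-9-oxonona-1,7-dien-4-yl acetate
Conditions: Ac2O (1.5 equiv), pyridine (3 equiv), 4-dimethylaminopyridine (5 mol%), CH2Cl2, 0 °C
Reagents that add atoms: acetic anhydride, CC(=O)OC(C)=O
Why: Nucleophile-catalysed acetylation installs the final C1 acetate before the carbonyl chemistry; no stereocentre is touched.

Step 5
Reactants: 10 (3S,4S,7E)-3,7-dimethyl-9-oxonona-1,7-dien-4-yl acetate, 11 propargyl acetate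
Product: 13 (4S,5E,9S,10S)-4-hydroxy-6,10-dimethyldodeca-5,11-dien-2-yne-1,9-diyl diacetate, via methylzinc alkoxide 12 (not isolated)
Conditions: Me2Zn (3 equiv), 11 (3 equiv), (R,R)-2,6-bis{[2-(hydroxydiphenylmethyl)pyrrolidin-1-yl]methyl}-4-methylphenol (ProPhenol, 20 mol%), Ph3PO (40 mol%), toluene, 4 °C; then pH 7 buffer
Reagents that add atoms: dimethylzinc, C[Zn]C (zinc and methyl are present only in intermediate 12)
Why: Zinc–ProPhenol catalytic asymmetric alkynylation, in which the dinuclear zinc complex binds the enal and the methylzinc acetylide and delivers the alkynyl group to the Re face to set C6 as S (germacrane C6; the ligand antipode is used if a Mosher check on 13 shows the opposite sense).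

Step 6
Reactants: 13 (4S,5E,9S,10S)-4-hydroxy-6,10-dimethyldodeca-5,11-dien-2-yne-1,9-diyl diacetate
Product: 14 (4S,5E,9S,10S)-4-[(methoxycarbonyl)oxy]-6,10-dimethyldodeca-5,11-dien-2-yne-1,9-diyl diacetate
Conditions: ClCO2Me (2 equiv), pyridine (4 equiv), CH2Cl2, 0 °C
Reagents that add atoms: methyl chloroformate, COC(=O)Cl
Why: Chloroformate acylation gives the carbonate leaving group that zerovalent palladium ionises under neutral conditions; C6 is not touched.

Step 7
Reactants: 14 (4S,5E,9S,10S)-4-[(methoxycarbonyl)oxy]-6,10-dimethyldodeca-5,11-dien-2-yne-1,9-diyl diacetate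
Product: 16 (3S,4S,7E)-8-[(2R)-4-(acetoxymethyl)-3-iodo-5-oxo-2,5-dihydrofuran-2-yl]-3,7-dimethylocta-1,7-dien-4-yl acetate, via (aR)-allenoate 15 (not isolated)
Conditions: Pd2(dba)3·CHCl3 (2.5 mol%), PPh3 (10 mol%), CO (1 atm), MeOH/THF, 0 °C; cold silica plug; then iodine (1.5 equiv), NaHCO3 (2 equiv), MeCN/H2O (10:1), 0 °C
Reagents that add atoms: carbon monoxide, [C-]#[O+]; iodine, [I][I]; water, O; methanol, CO (its methoxy group is present only in intermediate 15)
Why: Tsuji-type carbonylation, in which zerovalent palladium displaces the carbonate anti (SN2′) and the allenylpalladium inserts CO and is methanolysed to the aR allenoate, is followed by iodolactonization, which puts iodine on the central allene carbon and the ester oxygen anti on C6, so the axial chirality returns to C6 with net inversion and gives the glaucolide C6 configuration (descriptor R in 16).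

Step 8
Reactants: 16 (3S,4S,7E)-8-[(2R)-4-(acetoxymethyl)-3-iodo-5-oxo-2,5-dihydrofuran-2-yl]-3,7-dimethylocta-1,7-dien-4-yl acetate
Product: 18 (3S,4S,7E)-8-[(2R)-4-(acetoxymethyl)-3-iodo-5-oxo-2,5-dihydrofuran-2-yl]-1-hydroxy-3,7-dimethyloct-7-en-4-yl acetate, via B-alkyl-9-borabicyclo[3.3.1]nonane 17 (not isolated)
Conditions: 9-BBN (1.5 equiv), THF, 0 °C to rt; then pH 7 phosphate buffer, 30% H2O2, 0 °C
Reagents that add atoms: hydrogen peroxide, OO; 9-borabicyclo[3.3.1]nonane, B1C2CCCC1CCC2 (boron and the cyclooctanediyl unit are present only in intermediate 17)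
Why: Brown hydroboration–oxidation, since 9-BBN adds anti-Markovnikov to the monosubstituted alkene far faster than to the trisubstituted or the electron-poor butenolide alkene, and buffered peroxide avoids addition–elimination at the β-iodo lactone.

Step 9
Reactants: 18 (3S,4S,7E)-8-[(2R)-4-(acetoxymethyl)-3-iodo-5-oxo-2,5-dihydrofuran-2-yl]-1-hydroxy-3,7-dimethyloct-7-en-4-yl acetate
Product: 19 (3S,4S,7E)-8-[(2R)-4-(acetoxymethyl)-3-iodo-5-oxo-2,5-dihydrofuran-2-yl]-3,7-dimethyl-1-oxooct-7-en-4-yl acetate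
Conditions: Dess–Martin periodinane (1.3 equiv), CH2Cl2, 0 °C to rt
Reagents that add atoms: none
Why: Dess–Martin oxidation is neutral, so the iodobutenolide, the acetates and the C10 centre β to the new aldehyde are untouched.

Step 10
Reactants: 19 (3S,4S,7E)-8-[(2R)-4-(acetoxymethyl)-3-iodo-5-oxo-2,5-dihydrofuran-2-yl]-3,7-dimethyl-1-oxooct-7-en-4-yl acetate
Product: 21 (1S,6R,8S,10S)-1,13-diacetoxy-8-hydroxygermacra-4E,7(11)-dien-12,6-olide, via 8-O-trimethylsilyl ether 20 (not isolated)
Conditions: CrCl2 (15 mol%), N-[2-(4-isopropyl-4,5-dihydrooxazol-2-yl)-6-methylphenyl]methanesulfonamide (17 mol%), Et3N (30 mol%), NiCl2(2,9-dimethyl-1,10-phenanthroline) (3 mol%), Mn (3 equiv), Me3SiCl (2.5 equiv), LiCl (2 equiv), MeCN, 2 mM by syringe pump, rt; then citric acid, MeOH/H2O, 0 °C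
Reagents that add atoms: chlorotrimethylsilane, C[Si](C)(C)Cl (the silyl group is present only in intermediate 20)
Why: Proposed new method: a ligand-controlled catalytic asymmetric Nozaki–Hiyama–Kishi macrocyclization of a 4-iodo-2(5H)-furanone, in which zerovalent nickel inserts into the vinylogous acyl iodide, the alkenyl group passes to sulfonamide-bound trivalent chromium and this alkenylchromium adds to the tethered aldehyde through a compact transition state whose oxazoline isopropyl group shields one aldehyde face (ligand enantiomer chosen for 8S), while Mn returns chromium to the divalent state and Me3SiCl traps the alkoxide as 20 (which also stops acetyl migration from O13); the closest known reactions are intermolecular catalytic asymmetric Ni/Cr couplings of alkenyl iodides, including β-iodoenoates, and ligand-free Nozaki–Hiyama–Kishi macrocyclizations, whereas neither a 4-iodobutenolide partner nor a ligand-controlled ten-membered carbocycle closure has been shown.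

Step 11
Reactants: 21 (1S,6R,8S,10S)-1,13-diacetoxy-8-hydroxygermacra-4E,7(11)-dien-12,6-olide
Product: 22 (1S,6R,8S,10S)-1,13-diacetoxy-8-(methacryloyloxy)germacra-4E,7(11)-dien-12,6-olide
Conditions: methacrylic anhydride (2 equiv), Et3N (3 equiv), 4-dimethylaminopyridine (0.2 equiv), CH2Cl2, 0 °C
Reagents that add atoms: methacrylic anhydride, C=C(C)C(=O)OC(=O)C(C)=C
Why: Steglich-type acylation of the allylic C8 alcohol, run cold and short so the cis-disposed C13 acetate does not migrate; no stereocentre is touched.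

Step 12
Reactants: 22 (1S,6R,8S,10S)-1,13-diacetoxy-8-(methacryloyloxy)germacra-4E,7(11)-dien-12,6-olide
Product: 23 glaucolide K
Conditions: mCPBA (1.2 equiv), Na2HPO4 buffer, CH2Cl2, 0 °C
Reagents that add atoms: mCPBA (3-chloroperoxybenzoic acid), O=C(OO)c1cccc(Cl)c1
Why: Prilezhaev epoxidation touches only the electron-rich E-4,5-alkene (butenolide and methacrylate alkenes are electron-poor); in the conformer with H6 eclipsing the alkene (A(1,3) strain with C15) the ring chain covers the C7 face, so peripheral attack should place the epoxide oxygen syn to O6 and give 4R,5R (this face selectivity is a prediction, see risks).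

**Compound list**
1 | geranyl acetate, (2E)-3,7-dimethylocta-2,6-dien-1-yl acetate | CC(C)=CCC/C(C)=C/COC(C)=O | starting material
2 | 6,7-epoxygeranyl acetate (racemic; not isolated) | CC1(C)OC1CC/C(C)=C/COC(C)=O | intermediate
3 | 6,7-dihydroxy-6,7-dihydrogeranyl acetate (racemic; not isolated) | CC(C)(O)C(O)CC/C(C)=C/COC(C)=O | intermediate
4 | (2E)-3-methyl-6-oxohex-2-en-1-yl acetate | O=CCC/C(C)=C/COC(C)=O | intermediate
5 | (Z)-crotylboronic acid pinacol ester, 2-[(2Z)-but-2-en-1-yl]-4,4,5,5-tetramethyl-1,3,2-dioxaborolane | C/C=C\CB1OC(C)(C)C(C)(C)O1 | starting material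
6 | pinacol borate ester of 7 (not isolated) | C=C[C@H](C)[C@@H](OB1OC(C)(C)C(C)(C)O1)CC/C(C)=C/COC(C)=O | intermediate
7 | (2E,6S,7S)-6-hydroxy-3,7-dimethylnona-2,8-dien-1-yl acetate | C=C[C@H](C)[C@@H](O)CC/C(C)=C/COC(C)=O | intermediate
8 | (2E,6S,7S)-3,7-dimethylnona-2,8-diene-1,6-diol (not isolated) | C=C[C@H](C)[C@@H](O)CC/C(C)=C/CO | intermediate
9 | (2E,6S,7S)-6-hydroxy-3,7-dimethylnona-2,8-dienal | C=C[C@H](C)[C@@H](O)CC/C(C)=C/C=O | intermediate
10 | (3S,4S,7E)-3,7-dimethyl-9-oxonona-1,7-dien-4-yl acetate | C=C[C@H](C)[C@@H](OC(C)=O)CC/C(C)=C/C=O | intermediate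
11 | propargyl acetate, prop-2-yn-1-yl acetate | C#CCOC(C)=O | starting material
12 | methylzinc alkoxide of 13 (not isolated) | C=C[C@H](C)[C@@H](OC(C)=O)CC/C(C)=C/[C@H](O[Zn]C)C#CCOC(C)=O | intermediate
13 | (4S,5E,9S,10S)-4-hydroxy-6,10-dimethyldodeca-5,11-dien-2-yne-1,9-diyl diacetate | C=C[C@H](C)[C@@H](OC(C)=O)CC/C(C)=C/[C@H](O)C#CCOC(C)=O | intermediate
14 | (4S,5E,9S,10S)-4-[(methoxycarbonyl)oxy]-6,10-dimethyldodeca-5,11-dien-2-yne-1,9-diyl diacetate | C=C[C@H](C)[C@@H](OC(C)=O)CC/C(C)=C/[C@H](OC(=O)OC)C#CCOC(C)=O | intermediate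
15 | methyl (5E,9S,10S)-9-acetoxy-2-(acetoxymethyl)-6,10-dimethyldodeca-2,3,5,11-tetraenoate, allene axis aR (M) (not isolated) | C=C[C@H](C)[C@@H](OC(C)=O)CC/C(C)=C/C([H])=[C@]=C(COC(C)=O)C(=O)OC | intermediate
16 | (3S,4S,7E)-8-[(2R)-4-(acetoxymethyl)-3-iodo-5-oxo-2,5-dihydrofuran-2-yl]-3,7-dimethylocta-1,7-dien-4-yl acetate | C=C[C@H](C)[C@@H](OC(C)=O)CC/C(C)=C/[C@H]1OC(=O)C(COC(C)=O)=C1I | intermediate
17 | B-alkyl-9-borabicyclo[3.3.1]nonane from 16, boron on the terminal carbon (not isolated) | C1CC2CCCC(C1)B2CC[C@H](C)[C@@H](OC(C)=O)CC/C(C)=C/[C@H]1OC(=O)C(COC(C)=O)=C1I | intermediate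
18 | (3S,4S,7E)-8-[(2R)-4-(acetoxymethyl)-3-iodo-5-oxo-2,5-dihydrofuran-2-yl]-1-hydroxy-3,7-dimethyloct-7-en-4-yl acetate | OCC[C@H](C)[C@@H](OC(C)=O)CC/C(C)=C/[C@H]1OC(=O)C(COC(C)=O)=C1I | intermediate
19 | (3S,4S,7E)-8-[(2R)-4-(acetoxymethyl)-3-iodo-5-oxo-2,5-dihydrofuran-2-yl]-3,7-dimethyl-1-oxooct-7-en-4-yl acetate | O=CC[C@H](C)[C@@H](OC(C)=O)CC/C(C)=C/[C@H]1OC(=O)C(COC(C)=O)=C1I | intermediate
20 | 8-O-trimethylsilyl ether of 21 (not isolated) | C[Si](C)(C)O[C@H]1C[C@H](C)[C@@H](OC(C)=O)CC/C(C)=C/[C@H]2OC(=O)C(COC(C)=O)=C12 | intermediate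
21 | (1S,6R,8S,10S)-1,13-diacetoxy-8-hydroxygermacra-4E,7(11)-dien-12,6-olide | O[C@H]1C[C@H](C)[C@@H](OC(C)=O)CC/C(C)=C/[C@H]2OC(=O)C(COC(C)=O)=C12 | intermediate
22 | (1S,6R,8S,10S)-1,13-diacetoxy-8-(methacryloyloxy)germacra-4E,7(11)-dien-12,6-olide | C=C(C)C(=O)O[C@H]1C[C@H](C)[C@@H](OC(C)=O)CC/C(C)=C/[C@H]2OC(=O)C(COC(C)=O)=C12 | intermediate
23 | glaucolide K, (1S,4R,5R,6S,8S,10S)-1,13-diacetoxy-4,5-epoxy-8-(methacryloyloxy)germacr-7(11)-en-12,6-olide | C=C(C)C(=O)O[C@H]1C[C@H](C)[C@@H](OC(C)=O)CC[C@@]2(C)O[C@@H]2[C@H]2OC(=O)C(COC(C)=O)=C12 | target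

**Step count**
Total: 12 steps. Longest linear sequence: 12 steps (1 to 23); 5 and 11 are bought.

**Three steps most likely to fail**

Step 10 (the proposed new macrocyclization). The ten-membered closure may be slow, or the ligand may not override the ring's own preference at C8. The fallback sets out from 19 and uses only known chemistry. The classical ligand-free Nozaki–Hiyama–Kishi ring closure (CrCl2 6 equiv, NiCl2 2 mol%, DMSO/THF, 2 mM, rt) gives, through the dichlorochromium alkoxide F1, the C8-epimeric alcohol mixture F2. Dess–Martin oxidation turns both epimers into the 8-ketone F3. Corey–Bakshi–Shibata reduction (catecholborane with (S)- or (R)-1-methyl-3,3-diphenyltetrahydro-1H,3H-pyrrolo[1,2-c][1,3,2]oxazaborole, toluene, −78 °C) then sets 8S under reagent control and comes back to the route at 21.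

Step 7 (carbonylation and iodolactonization). The palladium intermediate is delocalised over the alkene, so central-to-axial transfer may erode. Vinylallene 15 can also undergo a 1,5-hydrogen shift if warmed, and its allenylic acetate may react further. The fallback sets out from 10 and drops the stereospecific transfer. Ligand-free alkynylation (Me2Zn, 11, N,N-dimethylethanolamine 20 mol%, toluene, rt) gives, through the methylzinc alkoxide mixture F4, the C6-epimeric alcohol F5. ClCO2Me/pyridine converts it into the C6-epimeric carbonate F6. The known enantioconvergent palladium-catalysed alkoxycarbonylation of racemic propargylic carbonates (Pd2(dba)3 with (R)- or (S)-5,5′-bis{bis(3,5-di-tert-butyl-4-methoxyphenyl)phosphino}-4,4′-bi-1,3-benzodioxole, CO, MeOH, rt) then funnels both epimers into the aR allenoate and comes back to the route at 15, which is iodolactonized as in step 7.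

Step 12 (final epoxidation). Peripheral attack could occur on the other alkene face if the ring prefers the other conformer. The fallback sets out from 21 and puts the epoxide in one step earlier under catalyst control. Shi epoxidation (1,2:4,5-di-O-isopropylidene-β-D-erythro-2,3-hexodiulo-2,6-pyranose, Oxone, NaHCO3-buffered MeCN/dimethoxymethane/H2O, 0 °C; the L-configured ketone if the other face is needed) gives the epoxy alcohol F7. Methacrylation as in step 11 then comes back to the route at 23.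

Further compounds
F1 | step 10 | dichlorochromium alkoxide of F2, C8 epimers (not isolated) | Cl[Cr](Cl)OC1C[C@H](C)[C@@H](OC(C)=O)CC/C(C)=C/[C@H]2OC(=O)C(COC(C)=O)=C12
F2 | step 10 | (1S,6R,10S)-1,13-diacetoxy-8-hydroxygermacra-4E,7(11)-dien-12,6-olide, mixture of C8 epimers | OC1C[C@H](C)[C@@H](OC(C)=O)CC/C(C)=C/[C@H]2OC(=O)C(COC(C)=O)=C12
F3 | step 10 | (1S,6R,10S)-1,13-diacetoxy-8-oxogermacra-4E,7(11)-dien-12,6-olide | O=C1C[C@H](C)[C@@H](OC(C)=O)CC/C(C)=C/[C@H]2OC(=O)C(COC(C)=O)=C12
F4 | step 7 | methylzinc alkoxide of F5, C4 epimers (not isolated) | C=C[C@H](C)[C@@H](OC(C)=O)CC/C(C)=C/C(O[Zn]C)C#CCOC(C)=O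
F5 | step 7 | (5E,9S,10S)-4-hydroxy-6,10-dimethyldodeca-5,11-dien-2-yne-1,9-diyl diacetate, mixture of C4 epimers | C=C[C@H](C)[C@@H](OC(C)=O)CC/C(C)=C/C(O)C#CCOC(C)=O
F6 | step 7 | (5E,9S,10S)-4-[(methoxycarbonyl)oxy]-6,10-dimethyldodeca-5,11-dien-2-yne-1,9-diyl diacetate, mixture of C4 epimers | C=C[C@H](C)[C@@H](OC(C)=O)CC/C(C)=C/C(OC(=O)OC)C#CCOC(C)=O
F7 | step 12 | (1S,4R,5R,6S,8S,10S)-1,13-diacetoxy-4,5-epoxy-8-hydroxygermacr-7(11)-en-12,6-olide | O[C@H]1C[C@H](C)[C@@H](OC(C)=O)CC[C@@]2(C)O[C@@H]2[C@H]2OC(=O)C(COC(C)=O)=C12
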